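The cyclopentenone ring (C8–C12, prostanoid numbering) is disconnected into C8–C9–C10 and C11–C12. A 2-bromo-4-oxycyclopent-2-enone is the condensation product of a 4-oxoaldehyde, and its carbonyl C9 sits between a CH2 (C8) and a CBr carbon (C10), the pattern of symmetrical 1,3-dibromoacetone. In one operation the chiral enamine of racemic 2-silyloxy-(Z)-dec-4-enal (C11–C20, Z-alkene already in place) is C-alkylated by dibromoacetone (C8–C12 bond, C12 carbinol stereocentre) and the iminium formed closes by Mannich condensation with loss of the amine (C10=C11). Aldol condensation at C8 with methyl (Z)-7-oxohept-5-enoate and desilylation complete the target.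

Key step: step 3

Remark: carbon atoms carry prostanoid numbers (C1 ester carbon, ring C8–C12, C20 terminal methyl); compounds 1, 5, 6, 10 and 11 are taken as commercial.

Step 1
Reactants: 1 (4Z)-dec-4-enal
Product: 2 tert-butyl[(4Z)-deca-1,4-dien-1-yloxy]dimethylsilane (C1=C2 as E/Z mixture)
Conditions: TBSOTf, Et3N, CH2Cl2, 0 °C to 23 °C
Reagents that add atoms: tert-butyldimethylsilyl trifluoromethanesulfonate, CC(C)(C)[Si](C)(C)OS(=O)(=O)C(F)(F)F
Why: Soft enolisation with silyl triflate and amine base (silyl enol ether formation) should convert the aldehyde into its enol silane without touching the isolated Z-alkene; no stereocentre is formed and the enol ether geometry is irrelevant because C12 is reset in steps 2 and 3.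

Step 2
Reactants: 2 tert-butyl[(4Z)-deca-1,4-dien-1-yloxy]dimethylsilane
Product: 4 rac-(4Z)-2-[(tert-butyldimethylsilyl)oxy]dec-4-enal, via silyloxy oxirane 3 (not isolated)
Conditions: dimethyldioxirane (1.0 equiv), acetone–CH2Cl2, −78 °C to 0 °C; then 23 °C
Reagents that add atoms: dimethyldioxirane, CC1(C)OO1
Why: Rubottom oxidation: the electron-rich enol ether should be epoxidised far faster than the 1,2-dialkyl alkene, and oxirane 3 opens with 1,4-silyl migration to the alpha-silyloxy aldehyde; C12 is formed racemic, which is harmless because it becomes planar again in enamine 7.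

Step 3
Reactants: 4 rac-(4Z)-2-[(tert-butyldimethylsilyl)oxy]dec-4-enal, 5 (2S,5S)-2,5-dimethylpyrrolidine, 6 1,3-dibromopropan-2-one
Product: 9 (4S)-2-bromo-4-[(tert-butyldimethylsilyl)oxy]-4-[(2Z)-oct-2-en-1-yl]cyclopent-2-en-1-one, via enamine 7 (not isolated), via iminium bromide 8 (not isolated)
Conditions: 5 (1.05 equiv), 4 Å molecular sieves, PhMe, 23 °C; then 6 (1.1 equiv), MeCN, −30 °C to 0 °C; then NaHCO3 (2 equiv), 40 °C; 5 recovered by acid extraction
Reagents that add atoms: none
Why: Proposed new method: condensation of 4 with the C2-symmetric amine 5 gives the tertiary enamine 7, whose carbon C12 attacks one CH2Br group of the symmetrical ketone 6 in an SN2 step (C8–C12 bond, quaternary carbinol centre) to give iminium salt 8; the bromo-enol of 8 then adds to the iminium carbon C11 (intramolecular Mannich reaction, C10–C11 bond) and E1cB loss of the amine leaves the C10=C11 bromoenone. The closest known chemistry is the Stork enamine alkylation of alpha-branched aldehyde enamines with alpha-halo ketones followed by aldol cyclisation of the 4-oxoaldehyde to a 4,4-disubstituted cyclopentenone, together with the asymmetric alkylation of ketone enamines of trans-2,5-dimethylpyrrolidine; an enantioselective version on an alpha-silyloxy aldehyde enamine with 1,3-dibromoacetone is not known. The ring closes by attack of enol carbon C10 on the exocyclic C11=N bond, formally a 5-(enolendo)-exo-trig closure, the mode of the classical 1,4-dicarbonyl to cyclopentenone condensation, which runs under equilibrating conditions. C12 is set by the auxiliary: the enamine should be Z (silyloxy oxygen cis to nitrogen, the larger allylic CH2 group turned away from the ring methyl groups), the pseudoaxial methyl group next to nitrogen blocks one face, and on this model the (2S,5S)-amine should lead to the (S)-configured product 9, whose quaternary C12 cannot epimerise afterwards. The step needs C- over N-alkylation, reaction at only one C–Br bond and cyclisation before any beta-elimination of the silyloxy group: a tertiary enamine has no N–H for pyrrole-type side reactions, both CH2Br groups of 6 are equivalent so the untouched one necessarily ends as the C10 bromide, and the alpha-bromo position C10 enolises more readily than C8.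

Step 4
Reactants: 10 methyl hex-5-enoate, 11 (2Z)-but-2-ene-1,4-diol
Product: 12 methyl (5Z)-7-hydroxyhept-5-enoate
Conditions: (1,3-dimesitylimidazolidin-2-ylidene)(2-isopropoxybenzylidene)(3,6-dichlorobenzene-1,2-dithiolato)ruthenium (5 mol %), 11 (2 equiv), THF, 22 °C
Reagents that add atoms: none
Why: Stereoretentive cross-metathesis with a ruthenium dithiolate alkylidene should transfer the Z-configured CH–CH2OH unit of 11 to the terminal alkene, so that the 5Z geometry is copied from the diol and the ester is tolerated.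

Step 5
Reactants: 12 methyl (5Z)-7-hydroxyhept-5-enoate
Product: 13 methyl (5Z)-7-oxohept-5-enoate
Conditions: PhI(OAc)2 (1.1 equiv), TEMPO (10 mol %), CH2Cl2, 0 °C to 23 °C; crude 13 used at once
Reagents that add atoms: none
Why: Nitroxyl-catalysed oxidation of the primary allylic alcohol under near-neutral conditions should stop at the aldehyde and keep the Z-alkene, provided the enal is used without storage.

Step 6
Reactants: 9 (4S)-2-bromo-4-[(tert-butyldimethylsilyl)oxy]-4-[(2Z)-oct-2-en-1-yl]cyclopent-2-en-1-one, 13 methyl (5Z)-7-oxohept-5-enoate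
Product: 15 methyl (5Z)-7-[(2S)-4-bromo-2-[(tert-butyldimethylsilyl)oxy]-2-[(2Z)-oct-2-en-1-yl]-5-oxocyclopent-3-en-1-yl]-7-hydroxyhept-5-enoate (C7/C8 epimer mixture), via lithium dienolate 14 (not isolated)
Conditions: LiN(iPr)2 (1.05 equiv), THF, −78 °C; then 13, −78 °C; AcOH, −78 °C
Reagents that add atoms: none
Why: Kinetic deprotonation at C8, the only enolisable position, gives the cross-conjugated dienolate 14, which should add to the aldehyde of 13 (aldol addition) faster than to its ester at −78 °C; the new C7 and C8 centres form as a mixture and are erased in step 7, and quaternary C12 is untouched.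

Step 7
Reactants: 15 methyl (5Z)-7-[(2S)-4-bromo-2-[(tert-butyldimethylsilyl)oxy]-2-[(2Z)-oct-2-en-1-yl]-5-oxocyclopent-3-en-1-yl]-7-hydroxyhept-5-enoate
Product: 17 methyl (5Z,7E)-7-[(2R)-4-bromo-2-[(tert-butyldimethylsilyl)oxy]-2-[(2Z)-oct-2-en-1-yl]-5-oxocyclopent-3-en-1-ylidene]hept-5-enoate, via mesylate 16 (not isolated)
Conditions: MsCl, Et3N (excess), CH2Cl2, −20 °C to 23 °C
Reagents that add atoms: none
Why: Mesylation of the C7 carbinol and E1cB elimination through the C8 enolate (aldol dehydration) should give the cross-conjugated dienone with the 7E geometry that places C6 away from the C9 carbonyl oxygen, while the 5Z alkene is not involved; the C12 descriptor changes from S to R only because C8 gains priority.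

Step 8
Reactants: 17 methyl (5Z,7E)-7-[(2R)-4-bromo-2-[(tert-butyldimethylsilyl)oxy]-2-[(2Z)-oct-2-en-1-yl]-5-oxocyclopent-3-en-1-ylidene]hept-5-enoate
Product: 18 methyl (5Z,7E)-7-[(2R)-4-bromo-2-hydroxy-2-[(2Z)-oct-2-en-1-yl]-5-oxocyclopent-3-en-1-ylidene]hept-5-enoate
Conditions: HF·pyridine, pyridine, THF, 0 °C to 23 °C
Reagents that add atoms: none
Why: Cleavage of the tertiary silyl ether with buffered HF (desilylation) should free the C12 hydroxyl without affecting the methyl ester, the bromodienone or the alkene geometries, and C12 is not a reacting centre.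

Compound list
1 | (4Z)-dec-4-enal | CCCCC/C=C\CCC=O | starting material
2 | tert-butyl[(4Z)-deca-1,4-dien-1-yloxy]dimethylsilane (C1=C2 E/Z mixture) | CCCCC/C=C\CC=CO[Si](C)(C)C(C)(C)C | intermediate
3 | 2-[(tert-butyldimethylsilyl)oxy]-3-[(2Z)-oct-2-en-1-yl]oxirane (racemic, not isolated) | CCCCC/C=C\CC1OC1O[Si](C)(C)C(C)(C)C | intermediate
4 | rac-(4Z)-2-[(tert-butyldimethylsilyl)oxy]dec-4-enal | CCCCC/C=C\CC(O[Si](C)(C)C(C)(C)C)C=O | intermediate
5 | (2S,5S)-2,5-dimethylpyrrolidine | C[C@H]1CC[C@H](C)N1 | starting material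
6 | 1,3-dibromopropan-2-one | BrCC(=O)CBr | starting material
7 | (2S,5S)-1-[(1Z,4Z)-2-[(tert-butyldimethylsilyl)oxy]deca-1,4-dien-1-yl]-2,5-dimethylpyrrolidine (not isolated) | CCCCC/C=C\C/C(O[Si](C)(C)C(C)(C)C)=C/N1[C@@H](C)CC[C@@H]1C | intermediate
8 | (2S,5S)-1-[(2S,4Z)-2-(3-bromo-2-oxopropyl)-2-[(tert-butyldimethylsilyl)oxy]dec-4-en-1-ylidene]-2,5-dimethylpyrrolidin-1-ium bromide (not isolated) | CCCCC/C=C\C[C@](O[Si](C)(C)C(C)(C)C)(CC(=O)CBr)C=[N+]1[C@@H](C)CC[C@@H]1C.[Br-] | intermediate
9 | (4S)-2-bromo-4-[(tert-butyldimethylsilyl)oxy]-4-[(2Z)-oct-2-en-1-yl]cyclopent-2-en-1-one | CCCCC/C=C\C[C@@]1(O[Si](C)(C)C(C)(C)C)C=C(Br)C(=O)C1 | intermediate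
10 | methyl hex-5-enoate | COC(=O)CCCC=C | starting material
11 | (2Z)-but-2-ene-1,4-diol | OC/C=C\CO | starting material
12 | methyl (5Z)-7-hydroxyhept-5-enoate | COC(=O)CCC/C=C\CO | intermediate
13 | methyl (5Z)-7-oxohept-5-enoate | COC(=O)CCC/C=C\C=O | intermediate
14 | lithium (3S)-5-bromo-3-[(tert-butyldimethylsilyl)oxy]-3-[(2Z)-oct-2-en-1-yl]cyclopenta-1,4-dien-1-olate (not isolated) | CCCCC/C=C\C[C@@]1(O[Si](C)(C)C(C)(C)C)C=C(Br)C([O-])=C1.[Li+] | intermediate
15 | methyl (5Z)-7-[(2S)-4-bromo-2-[(tert-butyldimethylsilyl)oxy]-2-[(2Z)-oct-2-en-1-yl]-5-oxocyclopent-3-en-1-yl]-7-hydroxyhept-5-enoate (C7/C8 epimer mixture) | CCCCC/C=C\C[C@@]1(O[Si](C)(C)C(C)(C)C)C=C(Br)C(=O)C1C(O)/C=C\CCCC(=O)OC | intermediate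
16 | methyl (5Z)-7-[(2S)-4-bromo-2-[(tert-butyldimethylsilyl)oxy]-2-[(2Z)-oct-2-en-1-yl]-5-oxocyclopent-3-en-1-yl]-7-[(methylsulfonyl)oxy]hept-5-enoate (not isolated) | CCCCC/C=C\C[C@@]1(O[Si](C)(C)C(C)(C)C)C=C(Br)C(=O)C1C(OS(C)(=O)=O)/C=C\CCCC(=O)OC | intermediate
17 | methyl (5Z,7E)-7-[(2R)-4-bromo-2-[(tert-butyldimethylsilyl)oxy]-2-[(2Z)-oct-2-en-1-yl]-5-oxocyclopent-3-en-1-ylidene]hept-5-enoate | CCCCC/C=C\C[C@@]1(O[Si](C)(C)C(C)(C)C)C=C(Br)C(=O)/C1=C/C=C\CCCC(=O)OC | intermediate
18 | methyl (5Z,7E)-7-[(2R)-4-bromo-2-hydroxy-2-[(2Z)-oct-2-en-1-yl]-5-oxocyclopent-3-en-1-ylidene]hept-5-enoate (bromovulone I) | CCCCC/C=C\C[C@@]1(O)C=C(Br)C(=O)/C1=C/C=C\CCCC(=O)OC | target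

Total step count: 8. Longest linear sequence: 6 steps (steps 1, 2, 3, 6, 7, 8); steps 4 and 5 make the side-chain aldehyde.

Steps most likely to fail

Step 3 (key step, proposed new method). The enamine may be alkylated on nitrogen, ketone 6 may be enolised instead of attacked, the enamine may form as a mixture of geometries, and the facial selectivity may be poor or of the opposite sense, so that 9 forms in low yield or low enantiomeric purity. The fallback uses known reactions, makes the two ring bonds one after the other, sets out from 4 and comes back at 9. O-Acylation of the potassium enolate of 4 (KN(SiMe3)2, allyl chloroformate, THF, −78 °C) would give prop-2-en-1-yl (1Z,4Z)-2-[(tert-butyldimethylsilyl)oxy]deca-1,4-dien-1-yl carbonate F1. Decarboxylative asymmetric allylic alkylation (Pd2(dba)3·CHCl3, N,N′-bis(2-diphenylphosphinobenzoyl)cyclohexane-1,2-diamine in the enantiomer that gives the R product, dioxane, 23 °C), the known route to alpha-tertiary hydroxy aldehydes, would give (2R,4Z)-2-[(tert-butyldimethylsilyl)oxy]-2-(prop-2-en-1-yl)dec-4-enal F2. Wacker oxidation of the terminal alkene (PdCl2, CuCl, O2, DMF–H2O) would give (2S,4Z)-2-[(tert-butyldimethylsilyl)oxy]-2-(2-oxopropyl)dec-4-enal F3, and aldol condensation (KOH, MeOH–THF, 0 °C) would give (4S)-4-[(tert-butyldimethylsilyl)oxy]-4-[(2Z)-oct-2-en-1-yl]cyclopent-2-en-1-one F4. Nucleophilic epoxidation of the enone (H2O2, NaOH, MeOH, 0 °C) would give (4S)-4-[(tert-butyldimethylsilyl)oxy]-2,3-epoxy-4-[(2Z)-oct-2-en-1-yl]cyclopentan-1-one F5, and opening by bromide at C10 followed by dehydration (MgBr2·OEt2, Et2O; then MsCl, Et3N) would return 9.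

Step 6. The Z-enal 13 may isomerise to the E-enal through gamma-deprotonation by the dienolate, the aldolate may revert on warming, and conjugate addition to the enal may compete. The fallback makes the 5Z alkene last, so that no Z-enal meets a base; it sets out from 9 and comes back at 17. Aldol condensation of 9 with 2,2-dimethoxyacetaldehyde (LiN(iPr)2, THF, −78 °C; then MsCl, Et3N) would give (4R,5E)-2-bromo-4-[(tert-butyldimethylsilyl)oxy]-5-(2,2-dimethoxyethylidene)-4-[(2Z)-oct-2-en-1-yl]cyclopent-2-en-1-one F6. Mild acetal hydrolysis (aqueous oxalic acid on silica, CH2Cl2) would give (2E)-2-[(2R)-4-bromo-2-[(tert-butyldimethylsilyl)oxy]-2-[(2Z)-oct-2-en-1-yl]-5-oxocyclopent-3-en-1-ylidene]acetaldehyde F7. A Z-selective Wittig reaction with the ylide from (5-methoxy-5-oxopentyl)triphenylphosphonium bromide F8 (made from methyl 5-bromopentanoate and PPh3; ylide with NaN(SiMe3)2, THF, −78 °C) would give 17.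

Step 7. Alkene geometry may be lost: the 7Z isomer may form, the C5=C6 bond may isomerise from Z to E through reversible conjugate addition of chloride or amine, and the allylic mesylate may undergo SN2′ substitution. The fallback forms the C7=C8 bond by olefination instead of elimination; it sets out from 9, replaces steps 6 and 7 and comes back at 17. Trapping the lithium dienolate of 9 with ClP(O)(OEt)2 would give diethyl (3S)-5-bromo-3-[(tert-butyldimethylsilyl)oxy]-3-[(2Z)-oct-2-en-1-yl]cyclopenta-1,4-dien-1-yl phosphate F9. A LiN(iPr)2-induced 1,3-phosphoryl shift from oxygen to carbon would give diethyl [(2R)-4-bromo-2-[(tert-butyldimethylsilyl)oxy]-2-[(2Z)-oct-2-en-1-yl]-5-oxocyclopent-3-en-1-yl]phosphonate F10. Horner–Wadsworth–Emmons reaction of F10 with 13 (LiCl, iPr2NEt, MeCN, 0 °C) should then give 17 with E preference and without an allylic leaving group.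

Further compounds
F1 | step 3 | prop-2-en-1-yl (1Z,4Z)-2-[(tert-butyldimethylsilyl)oxy]deca-1,4-dien-1-yl carbonate | CCCCC/C=C\C/C(O[Si](C)(C)C(C)(C)C)=C/OC(=O)OCC=C
F2 | step 3 | (2R,4Z)-2-[(tert-butyldimethylsilyl)oxy]-2-(prop-2-en-1-yl)dec-4-enal | CCCCC/C=C\C[C@](O[Si](C)(C)C(C)(C)C)(CC=C)C=O
F3 | step 3 | (2S,4Z)-2-[(tert-butyldimethylsilyl)oxy]-2-(2-oxopropyl)dec-4-enal | CCCCC/C=C\C[C@](O[Si](C)(C)C(C)(C)C)(CC(C)=O)C=O
F4 | step 3 | (4S)-4-[(tert-butyldimethylsilyl)oxy]-4-[(2Z)-oct-2-en-1-yl]cyclopent-2-en-1-one | CCCCC/C=C\C[C@@]1(O[Si](C)(C)C(C)(C)C)C=CC(=O)C1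
F5 | step 3 | (4S)-4-[(tert-butyldimethylsilyl)oxy]-2,3-epoxy-4-[(2Z)-oct-2-en-1-yl]cyclopentan-1-one (epoxide face not specified) | CCCCC/C=C\C[C@@]1(O[Si](C)(C)C(C)(C)C)C2OC2C(=O)C1
F6 | step 6 | (4R,5E)-2-bromo-4-[(tert-butyldimethylsilyl)oxy]-5-(2,2-dimethoxyethylidene)-4-[(2Z)-oct-2-en-1-yl]cyclopent-2-en-1-one | CCCCC/C=C\C[C@@]1(O[Si](C)(C)C(C)(C)C)C=C(Br)C(=O)/C1=C/C(OC)OC
F7 | step 6 | (2E)-2-[(2R)-4-bromo-2-[(tert-butyldimethylsilyl)oxy]-2-[(2Z)-oct-2-en-1-yl]-5-oxocyclopent-3-en-1-ylidene]acetaldehyde | CCCCC/C=C\C[C@@]1(O[Si](C)(C)C(C)(C)C)C=C(Br)C(=O)/C1=C/C=O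
F8 | step 6 | (5-methoxy-5-oxopentyl)triphenylphosphonium bromide | COC(=O)CCCC[P+](c1ccccc1)(c1ccccc1)c1ccccc1.[Br-]
F9 | step 7 | diethyl (3S)-5-bromo-3-[(tert-butyldimethylsilyl)oxy]-3-[(2Z)-oct-2-en-1-yl]cyclopenta-1,4-dien-1-yl phosphate | CCCCC/C=C\C[C@@]1(O[Si](C)(C)C(C)(C)C)C=C(Br)C(OP(=O)(OCC)OCC)=C1
F10 | step 7 | diethyl [(2R)-4-bromo-2-[(tert-butyldimethylsilyl)oxy]-2-[(2Z)-oct-2-en-1-yl]-5-oxocyclopent-3-en-1-yl]phosphonate (C8 epimer mixture) | CCCCC/C=C\C[C@@]1(O[Si](C)(C)C(C)(C)C)C=C(Br)C(=O)C1P(=O)(OCC)OCC
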